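## Retrosynthetic overview

1. The target comes from a tris-silyl keto acid by fluoride. The acid comes from neutral oxidation of a C2 hydroxymethyl group, and the aryl ketone from addition of a 2,5-bis(silyloxy)phenyllithium to a spiro γ-lactone whose carbonyl carbon becomes the ketone carbon.
2. The spirolactone comes from hydroboration and oxidative lactonisation of a 2-ethenyl-2-(hydroxymethyl)-2,3,4,7-tetrahydrooxepine: the vinyl group is the latent CH2C(=O)Ar arm and CH2OH the latent CO2H.
3. Key disconnection: the oxepine ring, the only ring that is built, is cut at O1–C2 and at C5=C6. This gives a C2–C3–C4–C5 unit (racemic 2-ethenyloxirane with a 3-(triphenylphosphonio)propyl arm) and an O1–C7–C6 unit (α-hydroxy ketone carrying the side chain). One flask joins them by palladium-catalysed enantioselective allylic etherification followed by intramolecular Wittig olefination.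
4. Enabling feature: ring atom C2 is a fully substituted ether carbon whose carboxyl and aroylmethyl arms can be carried as CH2OH and vinyl, which makes C2 the substituted terminus of a π-allylpalladium unit. Ring atom C6 is an alkene carbon flanked by C7H2–O1, which makes O1–C7–C6 an α-hydroxy ketone, so the seven ring atoms O1 and C2–C7 are supplied as 4 + 3.
5. Fragments: the epoxide from 5-chloropent-1-yne, the hydroxy ketone from 5-bromo-2-methylpent-2-ene, and the arene (carried in intact) from 2-bromobenzene-1,4-diol.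

Key step: step 7

Assumption: the (R,R) ligand is taken to deliver the oxygen to the face of the π-allyl unit that gives the (S)-configured tertiary ether; should the sense be the opposite, the (S,S) ligand is used with no other change.

Abbreviation: TBS = tert-butyldimethylsilyl; TBSO = tert-butyldimethylsilyloxy.

## Route

Step 1
Reactants: 1 5-chloropent-1-yne
Product: 2 2-(3-chloropropyl)buta-1,3-diene
Conditions: ethylene (1 atm), second-generation Grubbs catalyst RuCl2(=CHPh)(PCy3)(H2IMes) (3 mol %), toluene, 80 °C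
Reagents that add atoms: ethylene, C=C
Why: cross enyne metathesis with ethylene should convert the terminal alkyne into the 2-substituted 1,3-diene, the primary chloride being inert to the ruthenium carbene.

Step 2
Reactants: 2 2-(3-chloropropyl)buta-1,3-diene
Product: 3 (4-methylidenehex-5-en-1-yl)triphenylphosphonium chloride
Conditions: PPh3, NaI (10 mol %), BHT (trace), MeCN, 80 °C
Reagents that add atoms: triphenylphosphine, c1ccc(cc1)P(c1ccccc1)c1ccccc1
Why: SN2 quaternisation of the primary chloride under iodide (Finkelstein-type) catalysis should give the phosphonium salt that carries the latent C5 ylide carbon.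

Step 3
Reactants: 3 (4-methylidenehex-5-en-1-yl)triphenylphosphonium chloride
Product: 4 rac-[3-(2-ethenyloxiran-2-yl)propyl]triphenylphosphonium chloride
Conditions: mCPBA (1.0 equiv), NaHCO3, CH2Cl2, 0 °C
Reagents that add atoms: meta-chloroperbenzoic acid, OOC(=O)c1cccc(Cl)c1
Why: Prilezhaev epoxidation should take the more electron-rich 1,1-disubstituted alkene of the 2-alkyl diene, and the racemate is what the stereoconvergent step 7 needs.

Step 4
Reactants: 5 5-bromo-2-methylpent-2-ene
Product: 6 (2E)-5-bromo-2-methylpent-2-en-1-ol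
Conditions: SeO2 (10 mol %), t-BuOOH (2 equiv), salicylic acid (10 mol %), CH2Cl2, rt
Reagents that add atoms: tert-butyl hydroperoxide, CC(C)(C)OO
Why: Riley-type allylic oxidation (ene reaction, then [2,3]-sigmatropic shift) should hydroxylate the methyl group trans to the chain and so fix the (E) geometry of the side-chain alkene.

Step 5
Reactants: 6 (2E)-5-bromo-2-methylpent-2-en-1-ol
Product: 7 (2E)-5-bromo-2-methyl-1-(TBSO)pent-2-ene
Conditions: TBSCl, imidazole, CH2Cl2, 0 °C to rt
Reagents that add atoms: tert-butyldimethylsilyl chloride, CC(C)(C)[Si](C)(C)Cl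
Why: standard silylation of a primary allylic alcohol should protect it through the organometallic, basic and oxidative steps that follow.

Step 6
Reactants: 7 (2E)-5-bromo-2-methyl-1-(TBSO)pent-2-ene; 8 2-hydroxy-N-methoxy-N-methylacetamide
Product: 11 (5E)-1-hydroxy-6-methyl-7-(TBSO)hept-5-en-2-one, via Grignard reagent 9 (not isolated), via chloromagnesium alkoxide 10 (not isolated)
Conditions: 7, Mg, THF, rt; separately 8, i-PrMgCl (1.0 equiv), THF, −20 °C; 9 added to 10, −20 °C to rt; aq NH4Cl
Reagents that add atoms: none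
Why: Weinreb ketone synthesis, in which the chelated tetrahedral adduct should resist a second addition and release the α-hydroxy ketone only on work-up, the free hydroxyl being masked in the flask as its magnesium alkoxide.

Step 7
Reactants: 4 rac-[3-(2-ethenyloxiran-2-yl)propyl]triphenylphosphonium chloride; 11 (5E)-1-hydroxy-6-methyl-7-(TBSO)hept-5-en-2-one
Product: 13 [(2S)-2-ethenyl-6-[(3E)-4-methyl-5-(TBSO)pent-3-en-1-yl]-2,3,4,7-tetrahydrooxepin-2-yl]methanol, via phosphonium ether 12 (not isolated)
Conditions: Pd2(dba)3·CHCl3 (2.5 mol %), (R,R)-N,N'-(cyclohexane-1,2-diyl)bis[2-(diphenylphosphanyl)benzamide] (7.5 mol %), BEt3 (10 mol %), CH2Cl2, rt; then THF (0.01 M), KN(SiMe3)2 (2.2 equiv), −78 °C to rt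
Reagents that add atoms: none
Why: Zerovalent palladium should ionise racemic 4 to a π-allyl complex whose diastereomeric forms interconvert by π–σ–π exchange, while the borane ties the alkoxide of the opened epoxide to the hydroxyl oxygen of 11 and delivers it to the substituted allyl terminus, which forms the O1–C2 bond of 12 (dynamic kinetic asymmetric Tsuji–Trost etherification; the closest known type is the palladium/borane etherification of 2-alkyl-2-ethenyloxiranes with primary alcohols). The new quaternary stereocentre C2 is set in this event by the chiral diphosphine, which differentiates the two faces of the equilibrating allyl unit. Base then converts the phosphonium end into the non-stabilised ylide at C5, which attacks the only ketone carbon (C6) in an intramolecular Wittig reaction. The seven-membered ring is thus closed by carbonyl olefination across C5=C6, and a ring of this size admits only the cis (ring-Z) alkene, so no alkene geometry has to be controlled. The step needs branched over linear regioselectivity, secured by the internal boron-mediated delivery of oxygen, and clean ylide chemistry, secured by the absence of a second carbonyl group or another comparably acidic C–H bond in 12.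

Step 8
Reactants: 13 [(2S)-2-ethenyl-6-[(3E)-4-methyl-5-(TBSO)pent-3-en-1-yl]-2,3,4,7-tetrahydrooxepin-2-yl]methanol
Product: 15 2-[(2S)-2-(hydroxymethyl)-6-[(3E)-4-methyl-5-(TBSO)pent-3-en-1-yl]-2,3,4,7-tetrahydrooxepin-2-yl]ethan-1-ol, via alkylborane 14 (not isolated)
Conditions: 9-BBN (1.5 equiv), THF, 0 °C to rt; then NaOH (aq), H2O2, 0 °C
Reagents that add atoms: hydrogen peroxide, OO
Why: anti-Markovnikov hydroboration–oxidation with the bulky borane should take only the monosubstituted vinyl group and leave both trisubstituted alkenes untouched.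

Step 9
Reactants: 15 2-[(2S)-2-(hydroxymethyl)-6-[(3E)-4-methyl-5-(TBSO)pent-3-en-1-yl]-2,3,4,7-tetrahydrooxepin-2-yl]ethan-1-ol
Product: 17 (5S)-8-[(3E)-4-methyl-5-(TBSO)pent-3-en-1-yl]-2,6-dioxaspiro[4.6]undec-8-en-3-one, via lactol 16 (not isolated)
Conditions: TEMPO (20 mol %), PhI(OAc)2 (2.5 equiv), CH2Cl2, rt
Reagents that add atoms: none
Why: oxoammonium (TEMPO) oxidative lactonisation, in which the unhindered 2-hydroxyethyl carbinol should be oxidised before the neopentyl one, the carbonyl group closes onto the neighbouring hydroxymethyl group to lactol 16 and this is oxidised on to the lactone.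

Step 10
Reactants: 18 2-bromobenzene-1,4-diol
Product: 19 2-bromo-1,4-bis(TBSO)benzene
Conditions: TBSCl (2.4 equiv), imidazole, DMF, rt
Reagents that add atoms: tert-butyldimethylsilyl chloride, CC(C)(C)[Si](C)(C)Cl
Why: standard bis-silylation of the hydroquinone should give an aryl bromide fit for halogen–metal exchange and for fluoride deprotection at the end.

Step 11
Reactants: 17 (5S)-8-[(3E)-4-methyl-5-(TBSO)pent-3-en-1-yl]-2,6-dioxaspiro[4.6]undec-8-en-3-one; 19 2-bromo-1,4-bis(TBSO)benzene
Product: 21 1-[2,5-bis(TBSO)phenyl]-2-[(2S)-2-(hydroxymethyl)-6-[(3E)-4-methyl-5-(TBSO)pent-3-en-1-yl]-2,3,4,7-tetrahydrooxepin-2-yl]ethan-1-one, via aryllithium 20 (not isolated)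
Conditions: 19, n-BuLi (1.05 equiv), THF, −78 °C; then 17, −78 °C; AcOH, −78 °C
Reagents that add atoms: none
Why: bromine–lithium exchange followed by single addition of the aryllithium to the γ-lactone, whose lithium hemiketal alkoxide should survive at −78 °C and collapse to the aryl ketone only on the cold acidic quench, which also sets the neopentyl alcohol free.

Step 12
Reactants: 21 1-[2,5-bis(TBSO)phenyl]-2-[(2S)-2-(hydroxymethyl)-6-[(3E)-4-methyl-5-(TBSO)pent-3-en-1-yl]-2,3,4,7-tetrahydrooxepin-2-yl]ethan-1-one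
Product: 22 (2S)-2-{2-[2,5-bis(TBSO)phenyl]-2-oxoethyl}-6-[(3E)-4-methyl-5-(TBSO)pent-3-en-1-yl]-2,3,4,7-tetrahydrooxepine-2-carboxylic acid
Conditions: TEMPO (30 mol %), PhI(OAc)2 (2.5 equiv), MeCN/pH 7 phosphate buffer (1:1), rt
Reagents that add atoms: water, O
Why: oxoammonium oxidation of the primary alcohol through the aldehyde hydrate to the acid should proceed under near-neutral conditions, under which the β-alkoxy ketone cannot open by base-induced retro-oxa-Michael elimination, so C2 keeps its configuration.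

Step 13
Reactants: 22 (2S)-2-{2-[2,5-bis(TBSO)phenyl]-2-oxoethyl}-6-[(3E)-4-methyl-5-(TBSO)pent-3-en-1-yl]-2,3,4,7-tetrahydrooxepine-2-carboxylic acid
Product: 23 (2S)-2-[2-(2,5-dihydroxyphenyl)-2-oxoethyl]-6-[(3E)-5-hydroxy-4-methylpent-3-en-1-yl]-2,3,4,7-tetrahydrooxepine-2-carboxylic acid
Conditions: HF·pyridine, pyridine, THF, 0 °C to rt, argon
Reagents that add atoms: none
Why: fluoride cleavage of the two aryl silyl ethers and the allylic silyl ether under buffered, weakly acidic conditions should free the target without the base that would cause retro-oxa-Michael racemisation or chromanone formation.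

## Compound list

1 | 5-chloropent-1-yne | C#CCCCCl | starting material
2 | 2-(3-chloropropyl)buta-1,3-diene | C=CC(=C)CCCCl | intermediate
3 | (4-methylidenehex-5-en-1-yl)triphenylphosphonium chloride | C=CC(=C)CCC[P+](c1ccccc1)(c1ccccc1)c1ccccc1.[Cl-] | intermediate
4 | rac-[3-(2-ethenyloxiran-2-yl)propyl]triphenylphosphonium chloride | C=CC1(CCC[P+](c2ccccc2)(c2ccccc2)c2ccccc2)CO1.[Cl-] | intermediate
5 | 5-bromo-2-methylpent-2-ene | CC(C)=CCCBr | starting material
6 | (2E)-5-bromo-2-methylpent-2-en-1-ol | C/C(=C\CCBr)CO | intermediate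
7 | (2E)-5-bromo-2-methyl-1-(TBSO)pent-2-ene | C/C(=C\CCBr)CO[Si](C)(C)C(C)(C)C | intermediate
8 | 2-hydroxy-N-methoxy-N-methylacetamide | CON(C)C(=O)CO | starting material
9 | [(3E)-4-methyl-5-(TBSO)pent-3-en-1-yl]magnesium bromide | C/C(=C\CC[Mg]Br)CO[Si](C)(C)C(C)(C)C | intermediate
10 | chloromagnesium 2-[methoxy(methyl)amino]-2-oxoethanolate | CON(C)C(=O)CO[Mg]Cl | intermediate
11 | (5E)-1-hydroxy-6-methyl-7-(TBSO)hept-5-en-2-one | C/C(=C\CCC(=O)CO)CO[Si](C)(C)C(C)(C)C | intermediate
12 | [(4S)-4-(hydroxymethyl)-4-{[(5E)-6-methyl-2-oxo-7-(TBSO)hept-5-en-1-yl]oxy}hex-5-en-1-yl]triphenylphosphonium chloride | C/C(=C\CCC(=O)CO[C@@](C=C)(CO)CCC[P+](c1ccccc1)(c1ccccc1)c1ccccc1)CO[Si](C)(C)C(C)(C)C.[Cl-] | intermediate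
13 | [(2S)-2-ethenyl-6-[(3E)-4-methyl-5-(TBSO)pent-3-en-1-yl]-2,3,4,7-tetrahydrooxepin-2-yl]methanol | C/C(=C\CCC1=CCC[C@](C=C)(CO)OC1)CO[Si](C)(C)C(C)(C)C | intermediate
14 | 9-{2-[(2R)-2-(hydroxymethyl)-6-[(3E)-4-methyl-5-(TBSO)pent-3-en-1-yl]-2,3,4,7-tetrahydrooxepin-2-yl]ethyl}-9-borabicyclo[3.3.1]nonane (same spatial arrangement at C2 as in 13; the descriptor changes by priority only) | C/C(=C\CCC1=CCC[C@](CCB2C3CCCC2CCC3)(CO)OC1)CO[Si](C)(C)C(C)(C)C | intermediate
15 | 2-[(2S)-2-(hydroxymethyl)-6-[(3E)-4-methyl-5-(TBSO)pent-3-en-1-yl]-2,3,4,7-tetrahydrooxepin-2-yl]ethan-1-ol | C/C(=C\CCC1=CCC[C@](CCO)(CO)OC1)CO[Si](C)(C)C(C)(C)C | intermediate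
16 | (5S)-8-[(3E)-4-methyl-5-(TBSO)pent-3-en-1-yl]-2,6-dioxaspiro[4.6]undec-8-en-3-ol (both epimers at C3) | C/C(=C\CCC1=CCC[C@](CC(O)O2)(C2)OC1)CO[Si](C)(C)C(C)(C)C | intermediate
17 | (5S)-8-[(3E)-4-methyl-5-(TBSO)pent-3-en-1-yl]-2,6-dioxaspiro[4.6]undec-8-en-3-one | C/C(=C\CCC1=CCC[C@](CC(=O)O2)(C2)OC1)CO[Si](C)(C)C(C)(C)C | intermediate
18 | 2-bromobenzene-1,4-diol | Oc1ccc(O)c(Br)c1 | starting material
19 | 2-bromo-1,4-bis(TBSO)benzene | CC(C)(C)[Si](C)(C)Oc1ccc(O[Si](C)(C)C(C)(C)C)c(Br)c1 | intermediate
20 | [2,5-bis(TBSO)phenyl]lithium | CC(C)(C)[Si](C)(C)Oc1ccc(O[Si](C)(C)C(C)(C)C)c([Li])c1 | intermediate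
21 | 1-[2,5-bis(TBSO)phenyl]-2-[(2S)-2-(hydroxymethyl)-6-[(3E)-4-methyl-5-(TBSO)pent-3-en-1-yl]-2,3,4,7-tetrahydrooxepin-2-yl]ethan-1-one | C/C(=C\CCC1=CCC[C@](CC(=O)c2cc(O[Si](C)(C)C(C)(C)C)ccc2O[Si](C)(C)C(C)(C)C)(CO)OC1)CO[Si](C)(C)C(C)(C)C | intermediate
22 | (2S)-2-{2-[2,5-bis(TBSO)phenyl]-2-oxoethyl}-6-[(3E)-4-methyl-5-(TBSO)pent-3-en-1-yl]-2,3,4,7-tetrahydrooxepine-2-carboxylic acid | C/C(=C\CCC1=CCC[C@](CC(=O)c2cc(O[Si](C)(C)C(C)(C)C)ccc2O[Si](C)(C)C(C)(C)C)(C(=O)O)OC1)CO[Si](C)(C)C(C)(C)C | intermediate
23 | (2S)-2-[2-(2,5-dihydroxyphenyl)-2-oxoethyl]-6-[(3E)-5-hydroxy-4-methylpent-3-en-1-yl]-2,3,4,7-tetrahydrooxepine-2-carboxylic acid | C/C(=C\CCC1=CCC[C@](CC(=O)c2cc(O)ccc2O)(C(=O)O)OC1)CO | target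

## Step count and risks

Total step count: 13. Longest linear sequence: 9 steps (steps 4, 5, 6, 7, 8, 9, 11, 12, 13; the line through steps 1 to 3 is equally long).

Steps most likely to fail:

**Step 7.** Three processes threaten it. Proton transfer from the phosphonium α-CH2 group to the palladium-bound alkoxide during the etherification stage would start ylide chemistry (C-allylation, olefination out of sequence) before O1–C2 exists. The opened epoxide could be captured by the ketone oxygen instead of the hydroxyl group. The olefination could be slow because ring–chain hemiketalisation masks the ketone.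

The fallback sets out from 2 and 11 and comes back at 13. It separates the two bond formations and brings in phosphorus only after the ether is made. Diene 2 is epoxidised (mCPBA, NaHCO3, CH2Cl2) to rac-2-(3-chloropropyl)-2-ethenyloxirane F1. The same palladium/borane etherification of F1 with 11 should give the neutral chloro ether (5E)-1-{[(3S)-6-chloro-3-(hydroxymethyl)hex-1-en-3-yl]oxy}-6-methyl-7-(TBSO)hept-5-en-2-one F2. NaI and then PPh3 (MeCN, 60 °C) turn it into [(4S)-4-(hydroxymethyl)-4-{[(5E)-6-methyl-2-oxo-7-(TBSO)hept-5-en-1-yl]oxy}hex-5-en-1-yl]triphenylphosphonium iodide F3. KN(SiMe3)2 (THF, high dilution) then closes the ring to 13.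

**Step 11.** The hindered aryllithium may deprotonate the lactone next to the carbonyl group, after which β-elimination of the ring oxygen would open the oxepine. Double addition and anionic oxygen-to-carbon silyl migration (retro-Brook) in the ortho-silyloxy aryllithium are the other threats.

The fallback sets out from 17 and 19 and comes back at 21. Lactone 17 is opened with MeNH(OMe)·HCl and AlMe3 (CH2Cl2, 0 °C) to the hydroxy Weinreb amide 2-[(2S)-2-(hydroxymethyl)-6-[(3E)-4-methyl-5-(TBSO)pent-3-en-1-yl]-2,3,4,7-tetrahydrooxepin-2-yl]-N-methoxy-N-methylacetamide F4. Bromide 19 is converted with Mg and LiCl (THF) into [2,5-bis(TBSO)phenyl]magnesium bromide F5, a less basic nucleophile that does not undergo silyl migration. About 2.2 equiv of F5 should convert F4 into 21 through a chelated adduct that cannot add a second time.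

**Step 9.** First oxidation at the neopentyl carbinol instead of the 2-hydroxyethyl carbinol would lead to the regioisomeric lactone.

The fallback sets out from 13 and comes back at 17, bypassing the diol. Aldehyde-selective Wacker oxidation of the vinyl group of 13 (PdCl2(PhCN)2, CuCl2, AgNO2, O2, t-BuOH/MeNO2) puts the carbonyl group on the terminal carbon by construction. The aldehyde closes onto the neighbouring hydroxymethyl group to the same lactol 16, and Ag2CO3 on Celite (benzene, reflux) oxidises 16 to 17.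

Further compounds
F1 | step 7 | rac-2-(3-chloropropyl)-2-ethenyloxirane | C=CC1(CCCCl)CO1
F2 | step 7 | (5E)-1-{[(3S)-6-chloro-3-(hydroxymethyl)hex-1-en-3-yl]oxy}-6-methyl-7-(TBSO)hept-5-en-2-one | C/C(=C\CCC(=O)CO[C@@](C=C)(CO)CCCCl)CO[Si](C)(C)C(C)(C)C
F3 | step 7 | [(4S)-4-(hydroxymethyl)-4-{[(5E)-6-methyl-2-oxo-7-(TBSO)hept-5-en-1-yl]oxy}hex-5-en-1-yl]triphenylphosphonium iodide | C/C(=C\CCC(=O)CO[C@@](C=C)(CO)CCC[P+](c1ccccc1)(c1ccccc1)c1ccccc1)CO[Si](C)(C)C(C)(C)C.[I-]
F4 | step 11 | 2-[(2S)-2-(hydroxymethyl)-6-[(3E)-4-methyl-5-(TBSO)pent-3-en-1-yl]-2,3,4,7-tetrahydrooxepin-2-yl]-N-methoxy-N-methylacetamide | C/C(=C\CCC1=CCC[C@](CC(=O)N(C)OC)(CO)OC1)CO[Si](C)(C)C(C)(C)C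
F5 | step 11 | [2,5-bis(TBSO)phenyl]magnesium bromide | CC(C)(C)[Si](C)(C)Oc1ccc(O[Si](C)(C)C(C)(C)C)c([Mg]Br)c1
F0 | step 9 | none | none
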